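**Retrosynthetic overview**
- Dryocrassin ABBA ⇒ cut the three C–CH2–C bridges (formaldehyde): bis(butanoylphloroglucinol)methane plus two acetylfilicinic acid units; the two outer A–CH2–B bridges are formed last.
- Central B–CH2–B unit ⇒ butanoylphloroglucinol + formaldehyde; butanoylphloroglucinol ⇒ phloroglucinol + butanoyl chloride; phloroglucinol ⇒ benzene (threefold C–H borylation/oxidation).
- Acetylfilicinic acid ⇒ filicinic acid + acetyl chloride; filicinic acid ⇒ 3-ethoxycyclobutenone + methyl isobutyrate by a two-carbon (4→6) ring expansion that also installs the gem-dimethyl carbon (key step).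
- Ring order: ring A (cyclohexanetrione) by ring expansion; ring B from benzene; then B–CH2–B; then both A–CH2–B bridges.

Assumption: the target has no stereocentre and is achiral, so no enantiocontrol is needed; it is made as the tautomer drawn.

**Route**

Step 1
Reactants: 1 methyl 2-methylpropanoate (methyl isobutyrate); 2 3-ethoxycyclobut-2-en-1-one
Product: 7 filicinic acid (3,5-dihydroxy-4,4-dimethylcyclohexa-2,5-dien-1-one), via lithium ester enolate 3 (not isolated), via lithium cyclobutenolate adduct 4 (not isolated), via ring-opened lithium dienolate 5 (not isolated), via ethoxy enedione 6 (not isolated)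
Conditions: LiN(iPr)2 (1.1 equiv), THF, −78 °C; add 2, −78 → 50 °C; then 2 M HCl, THF/H2O, 50 °C
Reagents that add atoms: water, O
Why: Proposed new method: anionic two-carbon (4→6) ring expansion of an alkoxycyclobutenone by an α,α-disubstituted ester enolate – enolate 3 adds 1,2 to the strained carbonyl of 2 (as organolithiums do), the alkoxide 4 (racemic carbinol carbon, destroyed in the next event) releases ring strain by alkoxide-driven C1–C4 fragmentation (vinylogous retro-aldol) to the extended enolate 5, which has no acidic C–H at the quaternary carbon and so can only close by Dieckmann attack of its terminal CH2 on the ester to give six-membered 6, and acid then hydrolyses the vinylogous ester; the closest known reactions are the methoxide-catalysed ring expansion of tetramethylcyclobutane-1,3-dione (dimethylketene dimer) to hexamethylcyclohexane-1,3,5-trione, Stork–Danheiser 1,2-addition to 3-alkoxyenones and the Dieckmann condensation.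

Step 2
Reactants: 7 filicinic acid; 8 acetyl chloride
Product: 9 acetylfilicinic acid (2-acetyl-3,5-dihydroxy-6,6-dimethylcyclohexa-2,4-dien-1-one)
Conditions: AlCl3 (3 equiv), PhNO2, 25 → 60 °C; then ice, 1 M HCl
Reagents that add atoms: none
Why: Friedel–Crafts-type C-acylation of the enolised cyclic β-triketone (a vinylogous acid); the two ring CH positions are equivalent by symmetry and the aluminium-chelated 2-acyl product is deactivated, so 1.0 equiv of 8 should give mono-acylation; no stereocentre is formed.

Step 3
Reactants: 10 benzene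
Product: 12 phloroglucinol (benzene-1,3,5-triol), via tris(pinacolboryl)benzene 11 (not isolated)
Conditions: B2pin2 (1.6 equiv), [Ir(OMe)(cod)]2 (1.5 mol %), 4,4'-di-tert-butyl-2,2'-bipyridine (3 mol %), cyclohexane, 80 °C, sealed; evaporate; then 30% aq. H2O2, THF/NaH2PO4–Na2HPO4 buffer (pH 7), 0 → 25 °C
Reagents that add atoms: hydrogen peroxide, OO; bis(pinacolato)diboron, CC1(C)OB(OC1(C)C)B1OC(C)(C)C(C)(C)O1 (its atoms stay only in intermediate 11)
Why: Sterically controlled iridium-catalysed C–H borylation (Ishiyama–Miyaura–Hartwig) never places boron ortho to a boryl group, so the 1,3-diboryl arene can only go on to the 1,3,5-triboryl arene 11; peroxide oxidation of each C–B bond (1,2-aryl shift from boron to oxygen) gives the triol in one pot. The 1,4-diboryl isomer is a dead end, caps the yield near two thirds and ends as hydroquinone, removed by crystallisation.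

Step 4
Reactants: 12 phloroglucinol; 13 butanoyl chloride
Product: 14 1-(2,4,6-trihydroxyphenyl)butan-1-one (butanoylphloroglucinol)
Conditions: AlCl3 (3 equiv), PhNO2/CH2Cl2, 0 → 45 °C; then ice, 1 M HCl
Reagents that add atoms: none
Why: Friedel–Crafts acylation of the threefold-symmetric, very electron-rich arene gives a single regioisomer, and the chelated aryl ketone is deactivated towards a second acylation.

Step 5
Reactants: 14 butanoylphloroglucinol (3 equiv); 15 formaldehyde (1 equiv)
Product: 18 bis(3-butanoyl-2,4,6-trihydroxyphenyl)methane, via hydroxymethyl phenol 16 (not isolated), via ortho-quinone methide 17 (not isolated)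
Conditions: 37% aq. CH2O, 1% aq. KOH, 0 °C, 20 min; then 1 M HCl; excess 14 recovered
Reagents that add atoms: none
Why: Lederer–Manasse hydroxymethylation of the phenolate, loss of hydroxide to the ortho-quinone methide and Michael addition of a second phenolate (the classical methylene-bis-acylphloroglucinol synthesis); the two free positions of 14 are equivalent, and the excess of 14 suppresses oligomers.

Step 6
Reactants: 18 bis(3-butanoyl-2,4,6-trihydroxyphenyl)methane (1 equiv); 9 acetylfilicinic acid (3 equiv); 15 formaldehyde (2.2 equiv)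
Product: 22 dryocrassin ABBA, via hydroxymethyl trione 19 (not isolated), via methylidene trione 20 (not isolated), via mono-capped trimer 21 (not isolated)
Conditions: 1% aq. KOH, 37% aq. CH2O added over 1 h, 0 → 20 °C; then 1 M HCl; crystallisation
Reagents that add atoms: none
Why: Knoevenagel condensation of the vinylogous acid 9 with formaldehyde gives the strongly electrophilic 2-methylidene-1,3-dione 20, which is trapped in a Michael addition by the single free aromatic carbon on each ring of 18, twice; both partners have only one reactive carbon, so the connectivity is unambiguous, and no stereocentre is formed.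

**Compound list**
1 | methyl 2-methylpropanoate (methyl isobutyrate) | COC(=O)C(C)C | starting material
2 | 3-ethoxycyclobut-2-en-1-one | CCOC1=CC(=O)C1 | starting material
3 | lithium 1-methoxy-2-methylprop-1-en-1-olate (lithium enolate of 1) | [Li+].COC([O-])=C(C)C | intermediate
4 | lithium 3-ethoxy-1-(1-methoxy-2-methyl-1-oxopropan-2-yl)cyclobut-2-en-1-olate (racemic 1,2-adduct) | [Li+].CCOC1=CC([O-])(C1)C(C)(C)C(=O)OC | intermediate
5 | lithium (3E)-5-ethoxy-1-methoxy-2,2-dimethyl-1-oxohexa-3,5-dien-3-olate (ring-opened dienolate) | [Li+].COC(=O)C(C)(C)/C([O-])=C\C(OCC)=C | intermediate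
6 | 5-ethoxy-2,2-dimethylcyclohex-4-ene-1,3-dione (formed as its lithium enolate) | CCOC1=CC(=O)C(C)(C)C(=O)C1 | intermediate
7 | filicinic acid, 3,5-dihydroxy-4,4-dimethylcyclohexa-2,5-dien-1-one | CC1(C)C(O)=CC(=O)C=C1O | intermediate
8 | acetyl chloride | CC(=O)Cl | starting material
9 | acetylfilicinic acid, 2-acetyl-3,5-dihydroxy-6,6-dimethylcyclohexa-2,4-dien-1-one | CC(=O)C1=C(O)C=C(O)C(C)(C)C1=O | intermediate
10 | benzene | c1ccccc1 | starting material
11 | 1,3,5-tris(4,4,5,5-tetramethyl-1,3,2-dioxaborolan-2-yl)benzene | CC1(C)OB(OC1(C)C)c1cc(B2OC(C)(C)C(C)(C)O2)cc(B2OC(C)(C)C(C)(C)O2)c1 | intermediate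
12 | phloroglucinol, benzene-1,3,5-triol | Oc1cc(O)cc(O)c1 | intermediate
13 | butanoyl chloride | CCCC(=O)Cl | starting material
14 | 1-(2,4,6-trihydroxyphenyl)butan-1-one | CCCC(=O)c1c(O)cc(O)cc1O | intermediate
15 | formaldehyde | C=O | starting material
16 | 1-[2,4,6-trihydroxy-3-(hydroxymethyl)phenyl]butan-1-one | CCCC(=O)c1c(O)cc(O)c(CO)c1O | intermediate
17 | 2-butanoyl-3,5-dihydroxy-6-methylidenecyclohexa-2,4-dien-1-one (ortho-quinone methide) | CCCC(=O)C1=C(O)C=C(O)C(=C)C1=O | intermediate
18 | bis(3-butanoyl-2,4,6-trihydroxyphenyl)methane | CCCC(=O)c1c(O)cc(O)c(Cc2c(O)cc(O)c(C(=O)CCC)c2O)c1O | intermediate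
19 | 2-acetyl-3,5-dihydroxy-4-(hydroxymethyl)-6,6-dimethylcyclohexa-2,4-dien-1-one | CC(=O)C1=C(O)C(CO)=C(O)C(C)(C)C1=O | intermediate
20 | 2-acetyl-3-hydroxy-6,6-dimethyl-4-methylidenecyclohex-2-ene-1,5-dione | CC(=O)C1=C(O)C(=C)C(=O)C(C)(C)C1=O | intermediate
21 | 2-acetyl-4-[[3-butanoyl-5-[(3-butanoyl-2,4,6-trihydroxyphenyl)methyl]-2,4,6-trihydroxyphenyl]methyl]-3,5-dihydroxy-6,6-dimethylcyclohexa-2,4-dien-1-one (A–CH2–B–CH2–B) | CCCC(=O)c1c(O)cc(O)c(Cc2c(O)c(CC3=C(O)C(C)(C)C(=O)C(C(C)=O)=C3O)c(O)c(C(=O)CCC)c2O)c1O | intermediate
22 | dryocrassin ABBA | CCCC(=O)c1c(O)c(CC2=C(O)C(C)(C)C(=O)C(C(C)=O)=C2O)c(O)c(Cc2c(O)c(CC3=C(O)C(C)(C)C(=O)C(C(C)=O)=C3O)c(O)c(C(=O)CCC)c2O)c1O | target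

**Step count and risks**

Total step count: 6. Longest linear sequence: 4 (steps 3, 4, 5, 6: 10 → 12 → 14 → 18 → 22); ring A joins after 2 steps (1, 2).

The three steps most likely to fail:

First, step 1, the proposed new ring expansion. The adduct 4 may fail to fragment, or 5 may close intermolecularly. The fallback uses known chemistry and sets out from 1. Its lithium enolate 3 (2 equiv) is C-acetoacetylated with diketene (4-methylideneoxetan-2-one) in THF at −78 °C to give methyl 2,2-dimethyl-3,5-dioxohexanoate F1. This is then closed by intramolecular Claisen condensation of the methyl ketone onto the ester, with NaOMe in refluxing MeOH or through the 1,3-diketone dianion with LiN(iPr)2 (2.2 equiv). The quaternary carbon blocks every aldol mode, and the fallback comes back to the route at filicinic acid 7.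

Second, step 6, the double hetero-bridging. Homo-coupling of 9 (albaspidin-type A–CH2–A) and base-induced exchange of the bridges can erode the yield. The fallback sets out from 9, which is converted with dimethylmethylideneammonium iodide (CH2Cl2, 25 °C; Mannich reaction) into 2-acetyl-4-[(dimethylamino)methyl]-3,5-dihydroxy-6,6-dimethylcyclohexa-2,4-dien-1-one F4. F4 (2.2 equiv) is then heated with 18 in dioxane/AcOH at 80 °C. Thermal loss of dimethylamine releases the methylidene trione 20 slowly and in the absence of free 9, so only the aromatic carbons of 18 can trap it; the fallback comes back at the target 22.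

Third, step 3, the one-pot triple borylation/oxidation. Apart from the regiochemical ceiling noted in the step, the triol is sensitive to over-oxidation. The fallback sets out from benzene 10. Friedel–Crafts alkylation with 2-chloropropane and AlCl3 under equilibrating conditions gives 1,3,5-tri(propan-2-yl)benzene F2. Autoxidation (O2, N-hydroxyphthalimide cat., 75 °C) gives 1,3,5-tris(2-hydroperoxypropan-2-yl)benzene F3. Acid-catalysed Hock rearrangement (cat. H2SO4, acetone, 50 °C; threefold 1,2-aryl shift to oxygen) then comes back to the route at phloroglucinol 12.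

**Further compounds**
F1 | step 1 | methyl 2,2-dimethyl-3,5-dioxohexanoate | COC(=O)C(C)(C)C(=O)CC(=O)C
F2 | step 3 | 1,3,5-tri(propan-2-yl)benzene | CC(C)c1cc(C(C)C)cc(C(C)C)c1
F3 | step 3 | 1,3,5-tris(2-hydroperoxypropan-2-yl)benzene | CC(C)(OO)c1cc(C(C)(C)OO)cc(C(C)(C)OO)c1
F4 | step 6 | 2-acetyl-4-[(dimethylamino)methyl]-3,5-dihydroxy-6,6-dimethylcyclohexa-2,4-dien-1-one | CC(=O)C1=C(O)C(CN(C)C)=C(O)C(C)(C)C1=O
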